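61.0 µM of catalyst is what this reckoning counts as turning over: the charge of 86.0 µM less the 25 µM of impurity, which takes catalyst one for one. Each free catalyst meets impurity at 11.0 s⁻¹, faster than the 3.80 s⁻¹ at which substrate captures it.

| setting | Friday's | Monday's | Tuesday's | Saturday's |
|---|---|---|---|---|
| substrate | 2.0 mM | 2.0 mM | 2.0 mM | 2.0 mM |
| reagent | 1.00 equiv | 1.00 equiv | 1.00 equiv (fed, over 64.0 s) | 1.00 equiv |
| free catalyst | 4.3 mol% | 4.3 mol% | 4.3 mol% | 4.3 mol% |
| impurity | 25 µM | 25 µM | 25 µM | 25 µM |
| remark | a single well-mixed tank run continuously and read at steady state, 800 s in it on average | one stirred flow tank at steady state, fed with the mixture as stated, mean residence time 80 s | a stirred flask in which reagent is dosed at a steady rate over 64.0 s without added volume, worked up at 80 s | everything together in a closed stirred flask, run for 80 s |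
| time |  |  | 80 s | 80 s |

    catalyst intermediate C ⇌ released group + catalyst intermediate D (K1 = 0.0050 M, k1 = 3.0 s⁻¹)
    released group → by-product carried off (k2 = 0.011 s⁻¹)
    substrate + free catalyst ⇌ catalyst intermediate A (K3 = 12000 M⁻¹, k3 = 1900 M⁻¹ s⁻¹)
    free catalyst + impurity → spent catalyst (k4 = 4.4 × 10⁵ M⁻¹ s⁻¹)
    reagent + catalyst intermediate B → catalyst intermediate C (k5 = 760 M⁻¹ s⁻¹)
    free catalyst ⇌ dormant form (K6 = 1.6, k6 = 0.30 s⁻¹)
    catalyst intermediate A ⇌ catalyst intermediate B (K7 = 39, k7 = 3.3 s⁻¹)
    catalyst intermediate D → free catalyst + product (k8 = 160 s⁻¹)

* the set-up with the highest amount of product at the outlet or at the end, in percent of the substrate put in ("none" if the first two lie within 2 percentage points) (Friday's / Monday's / Tuesday's / Saturday's / none)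
* amount of product at the outlet or at the end, in percent of the substrate put in, Friday's
* amount of product at the outlet or at the end, in percent of the substrate put in, Monday's
* amount of product at the outlet or at the end, in percent of the substrate put in, Tuesday's
* amount of product at the outlet or at the end, in percent of the substrate put in, Saturday's

One turn of the catalyst (one turnover) takes the sum of the waits at its stations. With substrate at its charge, free catalyst and dormant form, once they stand at 1.6 of the latter to one of the former, wait on average 0.684 s for substrate. Catalyst intermediate B waits 0.658 s for reagent, and intermediates A, C and D take 0.643 s together. The way back from B is left out, at 0.0846 s⁻¹, slower than its 1.52 s⁻¹ forward at the charge, and so is the way back from A, at 0.158 s⁻¹, slower than its 3.3 s⁻¹ forward. A turn therefore takes 1.98 s.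

That gives 65.1 s for the emptying time, the substrate present divided by the rate at that moment. Substrate and reagent are charged equal and fall together, so the two waits for them lengthen in step with the falling concentration while the 0.643 s of intermediates A, C and D stays, and the emptying time drifts down towards 44.0 s at the dilute end.

Turn the question round: for Saturday's closed flask to beat Friday's tank, its remainder after 80 s would have to fall below the tank's. At a steady emptying time the closed flask decays exponentially, while a tank's remainder is that time over itself plus the stay. At 65.1 s the closed flask keeps 29.3% and Friday's tank 7.53%; at 44.0 s they keep 16.2% and 5.21%. The closed flask keeps more than Friday's tank in both cases, so this reckoning commits to Friday's tank first, between 92.5% and 94.8%. Saturday's flask follows at 70.7% to 83.8%, and Monday's tank lies at 55.1% to 64.5%. In Tuesday's flask the average portion of reagent has 48.0 s in the flask, less than the closed flask's 80 s, so it is placed below Saturday's without a figure.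

The forecast gave Friday's 93%, Monday's 58%, Tuesday's 60% and Saturday's 71%, and said of Friday's longer stay that it “outweighs its back-mixing penalty and makes it the clear winner”.

The simulation gives Friday's 93.6%, Monday's 59.1%, Tuesday's 60.5% and Saturday's 75.2%, with Friday's first. Read back through the tank law, with everything not yet product counted as remainder, these yields give an emptying time of 54.7 s in Friday's tank and 55.4 s in Monday's tank, both less than the 65.1 s at the charge and more than the 44.0 s of the dilute end. Against these readings, Friday's stay of 800 s comes to 14.6 emptying times and Monday's stay of 80 s to 1.44.

The numbers of this flask are assumed; the rest is arithmetic.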